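**Plan**

1. Locants are carotenoid ones: left ring C1–C6, chain C7–C15 and C15'–C7', right ring C6'–C1' (C1' = CMe2, C6' = CH). The retrosynthesis cuts C9=C10 (Horner–Wadsworth–Emmons), C11'=C12' (Wittig) and C7'=C8' (Julia–Kocienski), and last the right ring at C1'–C6'.
2. The right ring is a folded geranyl unit: C1'–C6' joins the gem-dimethyl carbon to a carbon five atoms away that carries the C5'(Me)=C4' alkene, and the sp2 carbon C2' next to CMe2 marks where an initiating oxygen can sit. It is therefore closed by Lewis-acid cyclisation of (R)-6,7-epoxygeranyl acetate, the laboratory copy of the cation–olefin closure by which carotenoid cyclases make ε-rings.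
3. The oxygen left on C2' is then taken out as the C2'=C3' double bond (ketone, dienyl triflate, formate reduction), so the acid-labile 2,4-diene is made only after the Lewis-acid step.
4. Forward order: epoxide, ring (the only ring closed in the route; the left ring is bought), C10 sulfone, C15 phosphonium salt, C27 aldehyde; separately the left-ring ketone is taken to a C13 ketophosphonate; the last step joins the two.
5. Stereochemistry: C6' comes from the Shi epoxide through a chair transition state (the relay centre C2' is then erased). C6 comes from axial addition to the ring ketone, steered by the C3 silyloxy group of the chiral-pool enone. C3 is finally inverted (Mitsunobu) to give the cis-3,6-diol.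

Key step: step 2

**Route**

Step 1
Reactants: 1 geranyl acetate
Product: 2 (R)-6,7-epoxygeranyl acetate
Conditions: D-fructose-derived Shi ketone (0.3 equiv), KHSO5 (as 2KHSO5·KHSO4·K2SO4), K2CO3, n-Bu4NHSO4, MeCN/CH2(OMe)2/aq. Na2B4O7 buffer, 0 °C
Reagents that add atoms: potassium peroxymonosulfate, [K+].[O-]S(=O)(=O)OO
Why: Shi epoxidation: the dioxirane formed from the chiral ketone transfers oxygen to the electron-rich distal trisubstituted alkene (the 2,3-alkene is deactivated by the allylic acetate) through a spiro transition state that should deliver the (R)-oxirane.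

Step 2
Reactants: 2 (R)-6,7-epoxygeranyl acetate
Product: 3 [(1S,5R)-5-hydroxy-2,6,6-trimethylcyclohex-2-en-1-yl]methyl acetate
Conditions: ZrCl4 (1.2 equiv, Lewis acid, not consumed), CH2Cl2, argon, 0 °C to 20 °C, 15 min; aq. NaHCO3
Reagents that add atoms: none
Why: ZrCl4 binds the oxirane oxygen, the tertiary C1'–O bond lengthens, the C5'=C6' alkene held five atoms away attacks C1' from the side opposite the leaving oxygen, and the tertiary C5' cation so formed loses the C4' proton to give the endocyclic alkene. The closest known reaction type is the Lewis-acid-promoted biomimetic cyclisation of 6,7-epoxygeranyl esters and longer epoxy-polyenes, the laboratory counterpart of the cation–olefin closure by which carotenoid cyclases build ε-rings. The ring closes in the 6-endo mode at both partners (both oxirane carbons and both alkene carbons become ring atoms, Markovnikov at each). The new stereocentre C6' is set by the oxirane carbon C2' through a chair transition state: anti-periplanar opening leaves the C2'–O bond equatorial, the E alkene places CH2OAc equatorial, so the two are 1,3-cis and the (R)-oxirane gives (S)-C6'. The step needs 6-endo instead of 5-exo opening (secured by the cation-stabilising gem-dimethyl oxirane carbon), loss of the C4' proton instead of a C5'-methyl or the C6' proton (kinetic preference at or below 20 °C with short contact; the exocyclic isomer is the expected by-product), and no hydride-shift rearrangement to a ketone (secured by the well-placed nucleophilic alkene). The oxygen that stays on C2' is the handle later removed as the C2'=C3' double bond, so the diene never meets the Lewis acid.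

Step 3
Reactants: 3 [(1S,5R)-5-hydroxy-2,6,6-trimethylcyclohex-2-en-1-yl]methyl acetate
Product: 4 (1R,5S)-5-(hydroxymethyl)-4,6,6-trimethylcyclohex-3-en-1-ol
Conditions: K2CO3 (0.2 equiv), MeOH, 20 °C
Reagents that add atoms: none
Why: Base-catalysed transesterification (methanolysis) of the acetate frees the primary alcohol without touching the two stereocentres.

Step 4
Reactants: 4 (1R,5S)-5-(hydroxymethyl)-4,6,6-trimethylcyclohex-3-en-1-ol
Product: 5 (1R,5S)-4,6,6-trimethyl-5-{[(1-phenyl-1H-tetrazol-5-yl)sulfanyl]methyl}cyclohex-3-en-1-ol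
Conditions: 1-phenyl-1H-tetrazole-5-thiol, PPh3, DIAD, THF, 0 °C to 20 °C
Reagents that add atoms: 1-phenyl-1H-tetrazole-5-thiol, Sc1nnnn1-c1ccccc1
Why: Mitsunobu thioetherification with the acidic tetrazole thiol takes place at the primary alcohol only, the secondary carbinol next to the quaternary carbon being too hindered to be activated.

Step 5
Reactants: 5 (1R,5S)-4,6,6-trimethyl-5-{[(1-phenyl-1H-tetrazol-5-yl)sulfanyl]methyl}cyclohex-3-en-1-ol
Product: 6 (1R,5S)-4,6,6-trimethyl-5-{[(1-phenyl-1H-tetrazol-5-yl)sulfonyl]methyl}cyclohex-3-en-1-ol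
Conditions: (NH4)6Mo7O24·4H2O (0.1 equiv), 30% aq. H2O2, EtOH, 0 °C to 20 °C
Reagents that add atoms: hydrogen peroxide, OO
Why: Molybdate-catalysed peroxide oxidation of the sulfide to the sulfone is chemoselective for sulfur in the presence of a trisubstituted alkene and a secondary alcohol, and is done before the oxidation-prone diene exists.

Step 6
Reactants: 6 (1R,5S)-4,6,6-trimethyl-5-{[(1-phenyl-1H-tetrazol-5-yl)sulfonyl]methyl}cyclohex-3-en-1-ol
Product: 7 (5S)-4,6,6-trimethyl-5-{[(1-phenyl-1H-tetrazol-5-yl)sulfonyl]methyl}cyclohex-3-en-1-one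
Conditions: Dess–Martin periodinane, NaHCO3, CH2Cl2, 0 °C to 20 °C
Reagents that add atoms: none
Why: Dess–Martin oxidation under bicarbonate buffer gives the β,γ-unsaturated ketone without shifting the alkene into conjugation; C6' is not alpha to the new carbonyl and keeps its configuration.

Step 7
Reactants: 7 (5S)-4,6,6-trimethyl-5-{[(1-phenyl-1H-tetrazol-5-yl)sulfonyl]methyl}cyclohex-3-en-1-one
Product: 8 (5S)-4,6,6-trimethyl-5-{[(1-phenyl-1H-tetrazol-5-yl)sulfonyl]methyl}cyclohexa-1,3-dien-1-yl trifluoromethanesulfonate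
Conditions: LiN(SiMe3)2 (1.05 equiv), THF, −78 °C; PhNTf2, −78 °C to 0 °C
Reagents that add atoms: N-phenylbis(trifluoromethanesulfonimide), O=S(=O)(N(c1ccccc1)S(=O)(=O)C(F)(F)F)C(F)(F)F
Why: Enol triflate formation: the ketone can enolise only toward the allylic C3' methylene (the other alpha carbon is quaternary, and these hydrogens are far more acidic than those next to the sulfone), and O-sulfonylation of the dienolate gives the conjugated dienyl triflate.

Step 8
Reactants: 8 (5S)-4,6,6-trimethyl-5-{[(1-phenyl-1H-tetrazol-5-yl)sulfonyl]methyl}cyclohexa-1,3-dien-1-yl trifluoromethanesulfonate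
Product: 9 1-phenyl-5-({[(1S)-2,6,6-trimethylcyclohexa-2,4-dien-1-yl]methyl}sulfonyl)-1H-tetrazole
Conditions: Pd(OAc)2 (5 mol %), PPh3 (10 mol %), HCO2H, n-Bu3N, DMF, 60 °C, argon
Reagents that add atoms: none
Why: Palladium-catalysed formate reduction of an enol triflate: oxidative addition of zerovalent palladium, exchange of triflate for formate, loss of CO2 and reductive elimination replace the C2' oxygen by hydrogen under non-acidic conditions, leaving the 2,4-diene and the C6' stereocentre intact.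

Step 9
Reactants: 9 1-phenyl-5-({[(1S)-2,6,6-trimethylcyclohexa-2,4-dien-1-yl]methyl}sulfonyl)-1H-tetrazole; 10 (2E)-3-methyl-4-oxobut-2-en-1-yl acetate
Product: 11 (2E,4E)-3-methyl-5-[(1S)-2,6,6-trimethylcyclohexa-2,4-dien-1-yl]penta-2,4-dien-1-yl acetate
Conditions: KN(SiMe3)2, DME, −60 °C; then 10, −60 °C to 20 °C, argon, dark
Reagents that add atoms: none
Why: Julia–Kocienski olefination: addition of the metalated sulfone to the aldehyde, Smiles rearrangement and loss of SO2 and tetrazolone should give the E C7'=C8' alkene (potassium counter-ion in DME), and since the carbanion sits on C7' the neighbouring C6' stereocentre is not touched.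

Step 10
Reactants: 11 (2E,4E)-3-methyl-5-[(1S)-2,6,6-trimethylcyclohexa-2,4-dien-1-yl]penta-2,4-dien-1-yl acetate
Product: 12 (2E,4E)-3-methyl-5-[(1S)-2,6,6-trimethylcyclohexa-2,4-dien-1-yl]penta-2,4-dien-1-ol
Conditions: K2CO3 (0.2 equiv), MeOH, 0 °C
Reagents that add atoms: none
Why: Mild methanolysis of the allylic acetate; carbonate is far too weak a base to remove the doubly allylic C6' hydrogen.

Step 11
Reactants: 12 (2E,4E)-3-methyl-5-[(1S)-2,6,6-trimethylcyclohexa-2,4-dien-1-yl]penta-2,4-dien-1-ol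
Product: 14 [(2E,4E)-3-methyl-5-[(1S)-2,6,6-trimethylcyclohexa-2,4-dien-1-yl]penta-2,4-dien-1-yl](triphenyl)phosphonium bromide, via allylic bromide 13 (not isolated)
Conditions: CBr4 (1.1 equiv), PPh3 (2.3 equiv), CH2Cl2, 0 °C to 20 °C
Reagents that add atoms: carbon tetrabromide, BrC(Br)(Br)Br; triphenylphosphine, c1ccc(cc1)P(c1ccccc1)c1ccccc1
Why: Appel bromination of the allylic alcohol under neutral conditions, followed by SN2 quaternisation of the reactive pentadienylic bromide by the excess PPh3 at its primary terminus, gives the phosphonium salt without acid.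

Step 12
Reactants: 15 (2E,4E,6E)-2,7-dimethylocta-2,4,6-trienedial; 16 diethyl {2-[methoxy(methyl)amino]-2-oxoethyl}phosphonate
Product: 17 (2E,4E,6E,8E)-N-methoxy-N,4,9-trimethyl-10-oxodeca-2,4,6,8-tetraenamide
Conditions: 16, NaH, THF, 0 °C; added to 15 (2 equiv), 0 °C to 20 °C
Reagents that add atoms: none
Why: Horner–Wadsworth–Emmons olefination of one aldehyde of the symmetrical dialdehyde (used in excess; the mono-adduct is less electrophilic through its longer conjugation) with the stabilised Weinreb phosphonate anion gives the E alkene and a masked aldehyde at C10.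

Step 13
Reactants: 14 [(2E,4E)-3-methyl-5-[(1S)-2,6,6-trimethylcyclohexa-2,4-dien-1-yl]penta-2,4-dien-1-yl](triphenyl)phosphonium bromide; 17 (2E,4E,6E,8E)-N-methoxy-N,4,9-trimethyl-10-oxodeca-2,4,6,8-tetraenamide
Product: 18 (2E,4E,6E,8E,10E,12E,14E)-N-methoxy-N,4,9,13-trimethyl-15-[(1S)-2,6,6-trimethylcyclohexa-2,4-dien-1-yl]pentadeca-2,4,6,8,10,12,14-heptaenamide
Conditions: NaOMe, CH2Cl2/MeOH, 0 °C to 20 °C, argon, dark; then heptane, 70 °C
Reagents that add atoms: none
Why: Wittig olefination with the semistabilised pentadienyl ylide forms C11'=C12', and the minor hindered Z isomer should equilibrate to E on gentle warming, as is usual for this position of a carotenoid chain.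

Step 14
Reactants: 18 (2E,4E,6E,8E,10E,12E,14E)-N-methoxy-N,4,9,13-trimethyl-15-[(1S)-2,6,6-trimethylcyclohexa-2,4-dien-1-yl]pentadeca-2,4,6,8,10,12,14-heptaenamide
Product: 19 (2E,4E,6E,8E,10E,12E,14E)-4,9,13-trimethyl-15-[(1S)-2,6,6-trimethylcyclohexa-2,4-dien-1-yl]pentadeca-2,4,6,8,10,12,14-heptaenal
Conditions: i-Bu2AlH, THF, −78 °C; aq. KNaC4H4O6
Reagents that add atoms: none
Why: Hydride reduction of the Weinreb amide stops at the chelated tetrahedral aluminium adduct, which releases the aldehyde only on work-up, so over-reduction is avoided.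

Step 15
Reactants: 20 (4R)-4-{[tert-butyl(dimethyl)silyl]oxy}cyclohex-2-en-1-one
Product: 22 (4R)-4-{[tert-butyl(dimethyl)silyl]oxy}-6,6-dimethylcyclohex-2-en-1-one, via monomethyl enone 21 (not isolated)
Conditions: LiN(i-Pr)2, THF, −78 °C; MeI; then LiN(i-Pr)2, −78 °C; MeI, −78 °C to 0 °C
Reagents that add atoms: iodomethane, CI
Why: Kinetic alkylation of the cross-conjugated alpha-prime lithium enolate, done twice, installs the gem-dimethyl group (future C1) without touching the silyloxy-bearing gamma carbon.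

Step 16
Reactants: 22 (4R)-4-{[tert-butyl(dimethyl)silyl]oxy}-6,6-dimethylcyclohex-2-en-1-one
Product: 25 (4R)-4-{[tert-butyl(dimethyl)silyl]oxy}-2,2-dimethyl-6-methylidenecyclohexan-1-one, via Mannich base 23 (not isolated), via trimethylammonium iodide 24 (not isolated)
Conditions: LiBH(s-Bu)3, THF, −78 °C; [Me2N=CH2]I, −78 °C to 20 °C; MeI, CH2Cl2; aq. NaHCO3
Reagents that add atoms: N,N-dimethylmethyleneiminium iodide, C=[N+](C)C.[I-]
Why: Conjugate hydride reduction gives the regiodefined enolate, a Mannich reaction with the iminium salt puts the aminomethyl group on it, and quaternisation followed by E1cB elimination of trimethylamine unveils the exocyclic methylene (future C5=C18).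

Step 17
Reactants: 25 (4R)-4-{[tert-butyl(dimethyl)silyl]oxy}-2,2-dimethyl-6-methylidenecyclohexan-1-one; 26 diethyl (3-oxobutan-2-yl)phosphonate
Product: 27 diethyl {4-[(1R,4R)-4-{[tert-butyl(dimethyl)silyl]oxy}-1-hydroxy-2,2-dimethyl-6-methylidenecyclohexyl]-3-oxobutan-2-yl}phosphonate
Conditions: 26, NaH, THF, 0 °C; n-BuLi, 0 °C; CeCl3, −78 °C; 25, −78 °C; AcOH, −78 °C
Reagents that add atoms: none
Why: Aldol-type addition of the phosphonate dianion (cerium-modified, hence 1,2-selective) through its terminal carbon: the nucleophile attacks the carbonyl axially, anti to the axial methyl of the neighbouring CMe2 group, in the chair that keeps the silyloxy group equatorial, so the new chain is cis to the silyloxy group and C6 is set as R; the phosphonate enolate in the adduct protects it from retro-aldol cleavage.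

Step 18
Reactants: 27 diethyl {4-[(1R,4R)-4-{[tert-butyl(dimethyl)silyl]oxy}-1-hydroxy-2,2-dimethyl-6-methylidenecyclohexyl]-3-oxobutan-2-yl}phosphonate
Product: 28 diethyl {4-[(1R,4R)-1,4-dihydroxy-2,2-dimethyl-6-methylidenecyclohexyl]-3-oxobutan-2-yl}phosphonate
Conditions: HF·pyridine, pyridine, THF, 0 °C to 20 °C
Reagents that add atoms: none
Why: Fluoride-mediated desilylation under pyridine buffer removes the silyl ether without dehydrating the tertiary allylic alcohol.

Step 19
Reactants: 28 diethyl {4-[(1R,4R)-1,4-dihydroxy-2,2-dimethyl-6-methylidenecyclohexyl]-3-oxobutan-2-yl}phosphonate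
Product: 29 (1S,4R)-4-[3-(diethoxyphosphoryl)-2-oxobutyl]-4-hydroxy-3,3-dimethyl-5-methylidenecyclohexyl 4-nitrobenzoate
Conditions: 4-nitrobenzoic acid, PPh3, DIAD, toluene, 0 °C to 20 °C
Reagents that add atoms: 4-nitrobenzoic acid, O=C(O)c1ccc(cc1)[N+](=O)[O-]
Why: Mitsunobu reaction: SN2 displacement of the activated secondary oxygen by 4-nitrobenzoate inverts C3 to the S configuration, the hindered tertiary alcohol not being activated.

Step 20
Reactants: 29 (1S,4R)-4-[3-(diethoxyphosphoryl)-2-oxobutyl]-4-hydroxy-3,3-dimethyl-5-methylidenecyclohexyl 4-nitrobenzoate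
Product: 30 diethyl {4-[(1R,4S)-1,4-dihydroxy-2,2-dimethyl-6-methylidenecyclohexyl]-3-oxobutan-2-yl}phosphonate
Conditions: K2CO3, MeOH, 0 °C
Reagents that add atoms: none
Why: Methanolysis of the activated aryl ester; the phosphonate-stabilised enolate present under these conditions shields the β-hydroxy ketone from retro-aldol cleavage.

Step 21
Reactants: 30 diethyl {4-[(1R,4S)-1,4-dihydroxy-2,2-dimethyl-6-methylidenecyclohexyl]-3-oxobutan-2-yl}phosphonate; 19 (2E,4E,6E,8E,10E,12E,14E)-4,9,13-trimethyl-15-[(1S)-2,6,6-trimethylcyclohexa-2,4-dien-1-yl]pentadeca-2,4,6,8,10,12,14-heptaenal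
Product: 31 CNP0261423.1
Conditions: LiCl, i-Pr2NEt, MeCN/THF, 20 °C, argon, dark
Reagents that add atoms: none
Why: Horner–Wadsworth–Emmons olefination under Masamune–Roush conditions (lithium-chelated ketophosphonate deprotonated by a tertiary amine) with the unhindered enal gives the E trisubstituted enone C9=C10, and the weak base leaves the tertiary β-hydroxy ketone, the free hydroxyls and the doubly allylic C6' hydrogen untouched.

**Compound list**

1 | geranyl acetate, (2E)-3,7-dimethylocta-2,6-dien-1-yl acetate | CC(C)=CCC/C(C)=C/COC(C)=O | starting material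
2 | (R)-6,7-epoxygeranyl acetate, (2E)-5-[(2R)-3,3-dimethyloxiran-2-yl]-3-methylpent-2-en-1-yl acetate | CC(=O)OC/C=C(\C)CC[C@H]1OC1(C)C | intermediate
3 | [(1S,5R)-5-hydroxy-2,6,6-trimethylcyclohex-2-en-1-yl]methyl acetate | CC(=O)OC[C@H]1C(C)=CC[C@@H](O)C1(C)C | intermediate
4 | (1R,5S)-5-(hydroxymethyl)-4,6,6-trimethylcyclohex-3-en-1-ol | OC[C@H]1C(C)=CC[C@@H](O)C1(C)C | intermediate
5 | (1R,5S)-4,6,6-trimethyl-5-{[(1-phenyl-1H-tetrazol-5-yl)sulfanyl]methyl}cyclohex-3-en-1-ol | c1ccc(cc1)-n2nnnc2SC[C@H]3C(C)=CC[C@@H](O)C3(C)C | intermediate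
6 | (1R,5S)-4,6,6-trimethyl-5-{[(1-phenyl-1H-tetrazol-5-yl)sulfonyl]methyl}cyclohex-3-en-1-ol | c1ccc(cc1)-n2nnnc2S(=O)(=O)C[C@H]3C(C)=CC[C@@H](O)C3(C)C | intermediate
7 | (5S)-4,6,6-trimethyl-5-{[(1-phenyl-1H-tetrazol-5-yl)sulfonyl]methyl}cyclohex-3-en-1-one | c1ccc(cc1)-n2nnnc2S(=O)(=O)C[C@H]3C(C)=CCC(=O)C3(C)C | intermediate
8 | (5S)-4,6,6-trimethyl-5-{[(1-phenyl-1H-tetrazol-5-yl)sulfonyl]methyl}cyclohexa-1,3-dien-1-yl trifluoromethanesulfonate | c1ccc(cc1)-n2nnnc2S(=O)(=O)C[C@H]3C(C)=CC=C(OS(=O)(=O)C(F)(F)F)C3(C)C | intermediate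
9 | 1-phenyl-5-({[(1S)-2,6,6-trimethylcyclohexa-2,4-dien-1-yl]methyl}sulfonyl)-1H-tetrazole | c1ccc(cc1)-n2nnnc2S(=O)(=O)C[C@H]3C(C)=CC=CC3(C)C | intermediate
10 | (2E)-3-methyl-4-oxobut-2-en-1-yl acetate (4-acetoxy-2-methylbut-2-enal) | CC(=O)OC/C=C(\C)C=O | starting material
11 | (2E,4E)-3-methyl-5-[(1S)-2,6,6-trimethylcyclohexa-2,4-dien-1-yl]penta-2,4-dien-1-yl acetate | CC(=O)OC/C=C(C)/C=C/[C@H]1C(C)=CC=CC1(C)C | intermediate
12 | (2E,4E)-3-methyl-5-[(1S)-2,6,6-trimethylcyclohexa-2,4-dien-1-yl]penta-2,4-dien-1-ol | OC/C=C(C)/C=C/[C@H]1C(C)=CC=CC1(C)C | intermediate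
13 | (6S)-6-[(1E,3E)-5-bromo-3-methylpenta-1,3-dien-1-yl]-1,5,5-trimethylcyclohexa-1,3-diene | BrC/C=C(C)/C=C/[C@H]1C(C)=CC=CC1(C)C | intermediate
14 | [(2E,4E)-3-methyl-5-[(1S)-2,6,6-trimethylcyclohexa-2,4-dien-1-yl]penta-2,4-dien-1-yl](triphenyl)phosphonium bromide | [Br-].C(/C=C(C)/C=C/[C@H]1C(C)=CC=CC1(C)C)[P+](c2ccccc2)(c3ccccc3)c4ccccc4 | intermediate
15 | (2E,4E,6E)-2,7-dimethylocta-2,4,6-trienedial | O=C/C(C)=C/C=C/C=C(C)/C=O | starting material
16 | diethyl {2-[methoxy(methyl)amino]-2-oxoethyl}phosphonate | CCOP(=O)(CC(=O)N(C)OC)OCC | starting material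
17 | (2E,4E,6E,8E)-N-methoxy-N,4,9-trimethyl-10-oxodeca-2,4,6,8-tetraenamide | CON(C)C(=O)/C=C/C(C)=C/C=C/C=C(C)/C=O | intermediate
18 | (2E,4E,6E,8E,10E,12E,14E)-N-methoxy-N,4,9,13-trimethyl-15-[(1S)-2,6,6-trimethylcyclohexa-2,4-dien-1-yl]pentadeca-2,4,6,8,10,12,14-heptaenamide | CON(C)C(=O)/C=C/C(C)=C/C=C/C=C(C)/C=C/C=C(C)/C=C/[C@H]1C(C)=CC=CC1(C)C | intermediate
19 | (2E,4E,6E,8E,10E,12E,14E)-4,9,13-trimethyl-15-[(1S)-2,6,6-trimethylcyclohexa-2,4-dien-1-yl]pentadeca-2,4,6,8,10,12,14-heptaenal | O=C/C=C/C(C)=C/C=C/C=C(C)/C=C/C=C(C)/C=C/[C@H]1C(C)=CC=CC1(C)C | intermediate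
20 | (4R)-4-{[tert-butyl(dimethyl)silyl]oxy}cyclohex-2-en-1-one | O=C1C=C[C@H](O[Si](C)(C)C(C)(C)C)CC1 | starting material
21 | (4R)-4-{[tert-butyl(dimethyl)silyl]oxy}-6-methylcyclohex-2-en-1-one (both C6 epimers) | O=C1C=C[C@H](O[Si](C)(C)C(C)(C)C)CC1C | intermediate
22 | (4R)-4-{[tert-butyl(dimethyl)silyl]oxy}-6,6-dimethylcyclohex-2-en-1-one | O=C1C=C[C@H](O[Si](C)(C)C(C)(C)C)CC1(C)C | intermediate
23 | (4S,6S)-4-{[tert-butyl(dimethyl)silyl]oxy}-6-[(dimethylamino)methyl]-2,2-dimethylcyclohexan-1-one (cis isomer) | CN(C)C[C@@H]1C[C@H](O[Si](C)(C)C(C)(C)C)CC(C)(C)C1=O | intermediate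
24 | {[(1S,5S)-5-{[tert-butyl(dimethyl)silyl]oxy}-3,3-dimethyl-2-oxocyclohexyl]methyl}(trimethyl)ammonium iodide | C[N+](C)(C)C[C@@H]1C[C@H](O[Si](C)(C)C(C)(C)C)CC(C)(C)C1=O.[I-] | intermediate
25 | (4R)-4-{[tert-butyl(dimethyl)silyl]oxy}-2,2-dimethyl-6-methylidenecyclohexan-1-one | C=C1C[C@H](O[Si](C)(C)C(C)(C)C)CC(C)(C)C1=O | intermediate
26 | diethyl (3-oxobutan-2-yl)phosphonate | CC(=O)C(C)P(=O)(OCC)OCC | starting material
27 | diethyl {4-[(1R,4R)-4-{[tert-butyl(dimethyl)silyl]oxy}-1-hydroxy-2,2-dimethyl-6-methylidenecyclohexyl]-3-oxobutan-2-yl}phosphonate (both epimers at the phosphorus-bearing carbon) | C=C1C[C@H](O[Si](C)(C)C(C)(C)C)CC(C)(C)[C@]1(O)CC(=O)C(C)P(=O)(OCC)OCC | intermediate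
28 | diethyl {4-[(1R,4R)-1,4-dihydroxy-2,2-dimethyl-6-methylidenecyclohexyl]-3-oxobutan-2-yl}phosphonate | C=C1C[C@H](O)CC(C)(C)[C@]1(O)CC(=O)C(C)P(=O)(OCC)OCC | intermediate
29 | (1S,4R)-4-[3-(diethoxyphosphoryl)-2-oxobutyl]-4-hydroxy-3,3-dimethyl-5-methylidenecyclohexyl 4-nitrobenzoate | C=C1C[C@@H](OC(=O)c2ccc(cc2)[N+](=O)[O-])CC(C)(C)[C@]1(O)CC(=O)C(C)P(=O)(OCC)OCC | intermediate
30 | diethyl {4-[(1R,4S)-1,4-dihydroxy-2,2-dimethyl-6-methylidenecyclohexyl]-3-oxobutan-2-yl}phosphonate | C=C1C[C@@H](O)CC(C)(C)[C@]1(O)CC(=O)C(C)P(=O)(OCC)OCC | intermediate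
31 | CNP0261423.1: all-E C40 ketocarotenoid with (3S,6R)-3,6-dihydroxy-5(18)-ene left ring, C7H2–C8(=O), and (6'S)-2,6,6-trimethylcyclohexa-2,4-dienyl right ring | C=C1C[C@@H](O)CC(C)(C)[C@]1(O)CC(=O)/C(C)=C/C=C/C(C)=C/C=C/C=C(C)/C=C/C=C(C)/C=C/[C@H]1C(C)=CC=CC1(C)C | target

**Step count and weak points**

Total: 21 steps. Longest linear sequence: 14 steps (steps 1–11, 13, 14, 21).

Step 17. The dianion may add in the conjugate sense to the very reactive exocyclic enone instead of to the hindered carbonyl, or the adduct may revert by retro-aldol cleavage on warming.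

Step 19. E2 loss of the activated C3 oxygen toward the allylic C4 hydrogen, or backside attack of the trans tertiary hydroxyl (cyclodehydration to a 3,6-ether), may outrun substitution by the carboxylate. The fallback inverts C3 by oxidation and reduction and sets out from 28. Bicarbonate-buffered Dess–Martin oxidation of the secondary carbinol gives the ring ketone diethyl {4-[(1R)-1-hydroxy-2,2-dimethyl-6-methylidene-4-oxocyclohexyl]-3-oxobutan-2-yl}phosphonate F1. An NADPH-dependent ketoreductase selected by screening for formation of the (S)-carbinol (glucose and glucose dehydrogenase for cofactor recycling, pH 7 buffer, 30 °C) reduces the unhindered ring ketone and overrides the substrate bias of hydride reagents. This comes back to the route at 30, so steps 19 and 20 are not needed.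

Step 21. Addition of the alpha-branched phosphonate anion to the long, vinylogously deactivated polyenal may be slow, and long exposure to base invites retro-aldol cleavage of the tertiary β-hydroxy ketone and E/Z scrambling. The fallback moves the last bond from C9=C10 to C11=C12 and sets out from 30 and 14.
- Horner–Wadsworth–Emmons reaction of 30 with the small, reactive aldehyde (tert-butyldimethylsilyloxy)acetaldehyde (LiCl, i-Pr2NEt, MeCN) gives (3E)-5-{[tert-butyl(dimethyl)silyl]oxy}-1-[(1R,4S)-1,4-dihydroxy-2,2-dimethyl-6-methylidenecyclohexyl]-3-methylpent-3-en-2-one F2.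
- HF·pyridine gives (3E)-1-[(1R,4S)-1,4-dihydroxy-2,2-dimethyl-6-methylidenecyclohexyl]-5-hydroxy-3-methylpent-3-en-2-one F3.
- CBr4/PPh3 at −20 °C (the primary allylic alcohol reacts first) and then more PPh3 give {(2E)-5-[(1R,4S)-1,4-dihydroxy-2,2-dimethyl-6-methylidenecyclohexyl]-3-methyl-4-oxopent-2-en-1-yl}(triphenyl)phosphonium bromide F4.
- In parallel, Wittig reaction of 14 with an excess of dialdehyde 15 (NaOMe) gives (2E,4E,6E,8E,10E,12E)-2,7,11-trimethyl-13-[(1S)-2,6,6-trimethylcyclohexa-2,4-dien-1-yl]trideca-2,4,6,8,10,12-hexaenal F5.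
- F4 and F5 are joined by a base-free Wittig reaction in 1,2-epoxybutane/EtOH at 60 °C, which forms C11=C12 and comes back to the route at 31.

**Further compounds**

F1 | step 19 | diethyl {4-[(1R)-1-hydroxy-2,2-dimethyl-6-methylidene-4-oxocyclohexyl]-3-oxobutan-2-yl}phosphonate | C=C1CC(=O)CC(C)(C)[C@]1(O)CC(=O)C(C)P(=O)(OCC)OCC
F2 | step 21 | (3E)-5-{[tert-butyl(dimethyl)silyl]oxy}-1-[(1R,4S)-1,4-dihydroxy-2,2-dimethyl-6-methylidenecyclohexyl]-3-methylpent-3-en-2-one | C=C1C[C@@H](O)CC(C)(C)[C@]1(O)CC(=O)/C(C)=C/CO[Si](C)(C)C(C)(C)C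
F3 | step 21 | (3E)-1-[(1R,4S)-1,4-dihydroxy-2,2-dimethyl-6-methylidenecyclohexyl]-5-hydroxy-3-methylpent-3-en-2-one | C=C1C[C@@H](O)CC(C)(C)[C@]1(O)CC(=O)/C(C)=C/CO
F4 | step 21 | {(2E)-5-[(1R,4S)-1,4-dihydroxy-2,2-dimethyl-6-methylidenecyclohexyl]-3-methyl-4-oxopent-2-en-1-yl}(triphenyl)phosphonium bromide | C=C1C[C@@H](O)CC(C)(C)[C@]1(O)CC(=O)/C(C)=C/C[P+](c2ccccc2)(c3ccccc3)c4ccccc4.[Br-]
F5 | step 21 | (2E,4E,6E,8E,10E,12E)-2,7,11-trimethyl-13-[(1S)-2,6,6-trimethylcyclohexa-2,4-dien-1-yl]trideca-2,4,6,8,10,12-hexaenal | O=C/C(C)=C/C=C/C=C(C)/C=C/C=C(C)/C=C/[C@H]1C(C)=CC=CC1(C)C
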